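Numbering: atoms are counted along the target SMILES (C1 = exocyclic CH2, C39 = ring A carbinol); ring A = C32/C33/C35/C37/C39, ring B = C2/C3/C27/C28/C30/C31/C32/C39, ring C = C3/C4/C5/C24/C26/C27, ring D = C5/C6/C10/C23/C24.
Enabling feature: ring D has one oxygenated carbon, C10, between isopropyl-bearing C6 and C23, and is fused to ring C through C5–C24 – what an alkyne (C5≡C6), a 1,1-disubstituted alkene (C24=C23) and CO leave behind after a [2+2+1] cycloaddition.
Cuts: C10–O ester; C35 oxidation level; C39–O; C28=C30 (metathesis); C31–C32 (conjugate allylation); C2–C39 (sp2–sp2 coupling); C5–C24, C6–C10 and C10–C23 (Pauson–Khand); C3–C4 and C27–C3 (succinate enolate alkylations).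
Forward: succinate enyne → rings C and D in one step → C10/C5/C6 reduction → arms at C27 and C3 → ring A joined at C2–C39 → allyl at C32 → ring B by ring-closing metathesis → C39–OH → C10 ester → diosphenol.
Stereochemistry: C27 from an oxazolidinone alkylation, C3 from dianion alkylation, C24 from the chair-like Pauson–Khand tether, C10 from a CBS reduction, C5/C6 from hydroxyl-directed hydrogenation, C32 from a chiral-pool C33 methyl centre (erased at the end), C39 from enolate hydroxylation anti to C31, C15 from Sharpless epoxidation, C19 from (S)-1-bromo-2-methylbutane.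

Key step: step 8

Assumption: β is the face of the C25 methyl; the step 6 dianion alkylation is taken to follow the usual sense for 2-substituted succinic 4-tert-butyl half-esters (new group anti to the existing one in the lithium-bridged dianion), which gives the (S,S) diastereomer.

Step 1
Reactants: 1 4-methylpent-4-enoic acid; 2 (R)-4-benzyl-1,3-oxazolidin-2-one
Product: 4 (R)-4-benzyl-3-(4-methylpent-4-enoyl)-1,3-oxazolidin-2-one, via mixed pivalic anhydride 3 (not isolated)
Conditions: t-BuCOCl, Et3N, THF, −20 °C; then 2, LiCl, −20 °C → rt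
Reagents that add atoms: none
Why: N-acylation of the oxazolidinone through the mixed pivalic anhydride is a standard entry to Evans imides and creates no stereocentre.

Step 2
Reactants: 4; 5 tert-butyl bromoacetate
Product: 6 tert-butyl (3S)-3-{[(4R)-4-benzyl-2-oxo-1,3-oxazolidin-3-yl]carbonyl}-5-methylhex-5-enoate
Conditions: NaN(SiMe3)2, THF, −78 °C; then 5, −78 → −40 °C
Reagents that add atoms: none
Why: Evans alkylation: the chelated Z-sodium enolate is alkylated on the face opposite the benzyl group, which sets C27 as S.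

Step 3
Reactants: 6
Product: 7 (2S)-4-tert-butoxy-2-(2-methylprop-2-en-1-yl)-4-oxobutanoic acid
Conditions: LiOH, H2O2, THF/H2O, 0 °C; aq. Na2SO3; HCl to pH 2
Reagents that add atoms: hydrogen peroxide (as LiOOH), OO
Why: Hydroperoxide cleavage of the exocyclic imide carbonyl is the standard racemisation-free removal of the auxiliary and leaves the tert-butyl ester untouched.

Step 4
Reactants: 8 3-methylbut-1-yne
Product: 9 4-methylpent-2-yn-1-ol
Conditions: n-BuLi, THF, −78 °C; (CH2O)n, −78 °C → rt; aq. NH4Cl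
Reagents that add atoms: formaldehyde (as paraformaldehyde), C=O
Why: Hydroxymethylation of a lithium acetylide with formaldehyde is a routine alkynylation.

Step 5
Reactants: 9
Product: 10 1-bromo-4-methylpent-2-yne
Conditions: PBr3, pyridine (cat.), Et2O, 0 °C
Reagents that add atoms: phosphorus tribromide, BrP(Br)Br
Why: Bromination of the primary propargylic alcohol with PBr3 is a routine SN2 substitution.

Step 6
Reactants: 7; 10
Product: 11 (2S,3S)-3-(tert-butoxycarbonyl)-7-methyl-2-(2-methylprop-2-en-1-yl)oct-5-ynoic acid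
Conditions: LiN(i-Pr)2 (2.2 equiv), THF, −78 °C; then 10, −78 → −20 °C; HCl to pH 2–3
Reagents that add atoms: none
Why: Alkylation of the dilithio carboxylate/ester-enolate of a 2-substituted succinic half-ester: the lithium-bridged dianion should take up the propargylic bromide on the face of C3 opposite the methallyl group on C27, giving the (S,S) diastereomer whose two carboxyl carbons become trans on ring C.

Step 7
Reactants: 11
Product: 12 1-tert-butyl 4-methyl (2S,3S)-2-(4-methylpent-2-yn-1-yl)-3-(2-methylprop-2-en-1-yl)butanedioate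
Conditions: MeI, K2CO3, DMF, rt
Reagents that add atoms: iodomethane, CI
Why: Carboxylate O-alkylation under mild carbonate conditions gives the methyl ester without touching the α-stereocentres or the tert-butyl ester.

Step 8
Reactants: 12
Product: 14 5-tert-butyl 6-methyl (5S,6S,7aS)-7a-methyl-2-oxo-3-(propan-2-yl)-2,4,5,6,7,7a-hexahydro-1H-indene-5,6-dicarboxylate, via alkyne–Co2(CO)6 complex 13 (not isolated)
Conditions: Co2(CO)8 (1.1 equiv), CH2Cl2, rt; then N-methylmorpholine N-oxide (8 equiv), CH2Cl2, 0 °C → rt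
Reagents that add atoms: dicobalt octacarbonyl (source of the C10 carbonyl), [C-]#[O+].[C-]#[O+].[C-]#[O+].[C-]#[O+].[C-]#[O+].[C-]#[O+].[C-]#[O+].[C-]#[O+].[Co].[Co]
Why: Co2(CO)8 first gives the alkyne complex 13; oxidative removal of one CO by the N-oxide opens a site for the C24=C23 alkene, which inserts into the Co–C5 bond (exo with respect to the tether, forming C5–C24 and ring C), and CO insertion with reductive elimination then forms C10–C23 and C6–C10, closing ring D as the cyclopentenone. This is an intramolecular Pauson–Khand reaction of a 1,7-enyne, a known class, used here at its demanding end (1,1-disubstituted alkene, branched alkyne substituent). Ring C closes by alkene insertion within the cobaltacycle and ring D by carbonylative reductive elimination, so the tether dictates the regiochemistry: isopropyl-bearing C6 ends α and C23 α′ to the new carbonyl C10. The only new stereocentre, quaternary C24, should be set by a chair-like arrangement of the C4–C3–C27–C26 tether with both esters equatorial, which puts the C25 methyl pseudo-axial and cis to the C3 ester (C24 S). The step needs cycloaddition to outrun alkyne oligomerisation and needs diastereoselectivity at C24; the trans vicinal esters serve both by favouring the folded conformer, and no other alkene or alkyne is present.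

Step 9
Reactants: 14
Product: 15 5-tert-butyl 6-methyl (2R,5S,6S,7aS)-2-hydroxy-7a-methyl-3-(propan-2-yl)-2,4,5,6,7,7a-hexahydro-1H-indene-5,6-dicarboxylate
Conditions: (S)-2-methyl-CBS-oxazaborolidine [(3aS)-1-methyl-3,3-diphenyltetrahydro-1H,3H-pyrrolo[1,2-c][1,3,2]oxazaborole] (0.3 equiv), BH3·SMe2, THF, −20 °C; MeOH
Reagents that add atoms: none
Why: Corey–Bakshi–Shibata reduction: with the substituted alkene carbon C6 as the large and C23 as the small ketone substituent the catalyst should deliver hydride to the β face and give the α-alcohol (C10 R) against the weak steric bias of the C25 methyl.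

Step 10
Reactants: 15
Product: 16 5-tert-butyl 6-methyl (2R,3R,3aS,5S,6S,7aS)-2-hydroxy-7a-methyl-3-(propan-2-yl)octahydro-1H-indene-5,6-dicarboxylate
Conditions: H2 (1–4 bar), [Ir(cod)(PCy3)(py)]PF6 (10 mol %), CH2Cl2, rt
Reagents that add atoms: none
Why: Hydroxyl-directed hydrogenation: the cationic iridium catalyst binds the C10 hydroxyl and adds H2 to the tetrasubstituted C5=C6 bond from the α face, which is also the face away from the C25 methyl, setting C5 (H α, trans ring fusion) and C6 (isopropyl β).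

Step 11
Reactants: 16
Product: 18 tert-butyl (2R,3R,3aS,5S,6S,7aS)-6-acetyl-2-hydroxy-7a-methyl-3-(propan-2-yl)octahydro-1H-indene-5-carboxylate, via Weinreb amide 17 (not isolated)
Conditions: MeNHOMe·HCl (1.6 equiv), MeMgCl (6 equiv), THF, −15 → 0 °C; aq. NH4Cl
Reagents that add atoms: methylmagnesium chloride, C[Mg]Cl
Why: One-pot Weinreb ketone synthesis: the magnesium amide converts the methyl ester to the N-methoxy-N-methylamide, which takes up one methyl Grignard as a stable chelate, while the hindered tert-butyl ester does not react.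

Step 12
Reactants: 18
Product: 19 tert-butyl (2R,3R,3aS,5S,6S,7aS)-2-hydroxy-7a-methyl-3-(propan-2-yl)-6-(prop-1-en-2-yl)octahydro-1H-indene-5-carboxylate
Conditions: Ph3PCH3Br, KOt-Bu (3 equiv each), THF, 0 °C → rt
Reagents that add atoms: methylenetriphenylphosphorane (from Ph3PCH3Br and KOt-Bu), C=P(c1ccccc1)(c1ccccc1)c1ccccc1
Why: Wittig methylenation turns the acetyl group into the isopropenyl group; if C27 enolises it returns to the more stable equatorial (trans) arrangement, and the tert-butyl ester is inert to the ylide.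

Step 13
Reactants: 19
Product: 21 (2R,3R,3aS,5S,6S,7aS)-2-[(tert-butyldimethylsilyl)oxy]-7a-methyl-3-(propan-2-yl)-6-(prop-1-en-2-yl)octahydro-1H-indene-5-carboxylic acid, via silyl ester 20 (not isolated)
Conditions: t-BuMe2SiOTf (3 equiv), 2,6-lutidine (6 equiv), CH2Cl2, 0 °C → rt; then K2CO3, MeOH/H2O, 0 °C; citric acid to pH 4
Reagents that add atoms: tert-butyldimethylsilyl triflate, CC(C)(C)[Si](C)(C)OS(=O)(=O)C(F)(F)F
Why: Silyl triflate with 2,6-lutidine silylates the C10 hydroxyl and at the same time dealkylates the tert-butyl ester to the silyl ester (loss of isobutene), a known non-protic cleavage that spares the isopropenyl group; mild methanolysis of the labile silyl ester then frees the acid.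

Step 14
Reactants: 21
Product: 22 1-[(2R,3R,3aS,5S,6S,7aS)-2-[(tert-butyldimethylsilyl)oxy]-7a-methyl-3-(propan-2-yl)-6-(prop-1-en-2-yl)octahydro-1H-inden-5-yl]ethan-1-one
Conditions: MeLi (3.5 equiv), Et2O, 0 °C; inverse quench into aq. NH4Cl
Reagents that add atoms: methyllithium, [Li]C
Why: Addition of methyllithium to the lithium carboxylate gives the stable dilithio gem-diolate, which collapses to the methyl ketone only on work-up (classical acid-to-methyl-ketone conversion).

Step 15
Reactants: 22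
Product: 23 2,4,6-tri(propan-2-yl)benzenesulfonyl hydrazone of 22
Conditions: 2,4,6-(i-Pr)3C6H2SO2NHNH2, THF, HCl (cat.), rt
Reagents that add atoms: 2,4,6-tri(propan-2-yl)benzenesulfonohydrazide, CC(C)c1cc(C(C)C)c(S(=O)(=O)NN)c(C(C)C)c1
Why: Condensation of the methyl ketone with the arenesulfonyl hydrazide gives the hydrazone for the Shapiro reaction, the triisopropyl arene preventing ortho-lithiation later.

Step 16
Reactants: 24 (R)-4-[(tert-butyldimethylsilyl)oxy]cyclopent-2-en-1-one
Product: 26 (R)-4-methylcyclopent-2-en-1-one, via 3-methyl-4-silyloxy ketone 25 (not isolated)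
Conditions: Me2CuLi (from MeLi and CuI), Et2O, −78 °C; aq. NH4Cl; then DBU, CH2Cl2, 0 °C → rt
Reagents that add atoms: lithium dimethylcuprate (from MeLi and CuI), [Li+].C[Cu-]C
Why: Cuprate conjugate addition anti to the silyloxy group followed by E1cB loss of silanol is the known route from 4-silyloxycyclopentenones to 4-alkylcyclopentenones and transfers the chirality to the methyl-bearing carbon (later C33, R).

Step 17
Reactants: 26
Product: 27 (R)-2-iodo-4-methylcyclopent-2-en-1-one
Conditions: I2, pyridine, CH2Cl2, 0 °C → rt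
Reagents that add atoms: iodine, II
Why: α-Iodination of the enone by the iodine/pyridine addition–elimination sequence gives the 2-iodoenone needed as cross-coupling partner.

Step 18
Reactants: 23; 27
Product: 30 (4R)-4-methyl-2-{1-[(2R,3R,3aS,5S,6S,7aS)-2-[(tert-butyldimethylsilyl)oxy]-7a-methyl-3-(propan-2-yl)-6-(prop-1-en-2-yl)octahydro-1H-inden-5-yl]ethenyl}cyclopent-2-en-1-one, via alkenyllithium 28 (not isolated), via alkenylzinc chloride 29 (not isolated)
Conditions: n-BuLi (2.1 equiv), THF, −78 → 0 °C; ZnCl2, THF, 0 °C; then 27, Pd(PPh3)4 (5 mol %), THF, rt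
Reagents that add atoms: none
Why: Shapiro reaction (syn-deprotonation at the methyl group, loss of N2 and sulfinate) gives the 1,1-disubstituted alkenyllithium regiospecifically, and transmetalation to zinc allows a Negishi coupling with the α-iodoenone under zerovalent palladium catalysis, forming C2–C39 without disturbing C3 or C33.

Step 19
Reactants: 30
Product: 32 (2S,3S,4R)-4-methyl-3-(prop-2-en-1-yl)-2-{1-[(2R,3R,3aS,5S,6S,7aS)-2-[(tert-butyldimethylsilyl)oxy]-7a-methyl-3-(propan-2-yl)-6-(prop-1-en-2-yl)octahydro-1H-inden-5-yl]ethenyl}cyclopentan-1-one, via C39 epimer 31 (not isolated)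
Conditions: CH2=CHCH2SiMe3 (3 equiv), TiCl4 (1.2 equiv), CH2Cl2, −78 °C; aq. NaHCO3; then Et3N, CH2Cl2, rt
Reagents that add atoms: allyltrimethylsilane, C=CC[Si](C)(C)C
Why: Hosomi–Sakurai conjugate allylation: the allylsilane attacks the TiCl4-activated enone at C32 anti to the neighbouring C33 methyl (C32 S), and amine-mediated equilibration of the acidic C39–H leaves the alkenyl group trans to the allyl group.

Step 20
Reactants: 32
Product: 33 tetracyclic ketone (rings A–D; C37 ketone; C39–H trans to H32 with C39 S, C32 S, C33 R; C2 exo-methylene; 28Z; C10 silyl ether)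
Conditions: second-generation Hoveyda–Grubbs catalyst [RuCl2(SIMes)(=CH-C6H4-2-Oi-Pr)] (15 mol %), 1,4-benzoquinone (20 mol %), toluene (1 mM), 90 °C
Reagents that add atoms: none
Why: Ring-closing metathesis of the allyl and isopropenyl groups closes ring B with the ring-enforced Z trisubstituted C28=C30 alkene; with the C2 methylene trans to the allyl group on ring A no five-membered ring can form, so the eight-membered ring is the only cyclic outlet.

Step 21
Reactants: 33
Product: 34 tetracyclic α-ketol (C39–OH cis to H32 with C39 S; otherwise as 33)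
Conditions: KN(SiMe3)2 (1.05 equiv), THF, −78 → −30 °C; then 3-phenyl-2-(phenylsulfonyl)oxaziridine, −78 °C; aq. NH4Cl
Reagents that add atoms: 3-phenyl-2-(phenylsulfonyl)oxaziridine, O=S(=O)(c1ccccc1)N1OC1c1ccccc1
Why: Enolate hydroxylation with an N-sulfonyloxaziridine: the doubly activated C39–H gives the extended potassium enolate under equilibrating conditions, which reacts at its α-carbon, and oxygen is delivered to the face of C39 opposite C31 (the H32 face), giving the cis-fused α-ketol.

Step 22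
Reactants: 34
Product: 35 tetracyclic diol (C10–OH and C39–OH free; otherwise as 34)
Conditions: HF·pyridine, pyridine, THF, 0 °C → rt
Reagents that add atoms: none
Why: Fluoride cleavage of the secondary silyl ether under buffered conditions frees the C10 hydroxyl and leaves the α-ketol and both alkenes intact.

Step 23
Reactants: 36 (S)-1-bromo-2-methylbutane
Product: 37 (S)-4-methylhex-1-yne
Conditions: LiC≡CH·H2NCH2CH2NH2, DMSO, 10 °C → rt
Reagents that add atoms: lithium acetylide (ethane-1,2-diamine complex), [Li]C#C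
Why: SN2 alkynylation of the primary bromide extends the chain without touching the chiral-pool stereocentre (later C19, S).

Step 24
Reactants: 37
Product: 39 (2E,5S)-3,5-dimethylhept-2-en-1-ol, via alkenylalane 38 (not isolated)
Conditions: AlMe3 (2 equiv), Cp2ZrCl2 (0.2 equiv), CH2Cl2, 0 °C → rt; n-BuLi, THF, −78 °C; (CH2O)n, → rt; aq. HCl
Reagents that add atoms: trimethylaluminium, C[Al](C)C; formaldehyde (as paraformaldehyde), C=O
Why: Zirconium-catalysed carboalumination (Negishi) adds methyl and aluminium syn across the terminal alkyne, and the derived aluminate is hydroxymethylated with retention, giving the E trisubstituted allylic alcohol.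

Step 25
Reactants: 39
Product: 40 [(2R,3R)-3-methyl-3-[(2S)-2-methylbutyl]oxiran-2-yl]methanol
Conditions: Ti(Oi-Pr)4 (10 mol %), D-(−)-diethyl tartrate (12 mol %), t-BuOOH, 4 Å molecular sieves, CH2Cl2, −20 °C
Reagents that add atoms: tert-butyl hydroperoxide, CC(C)(C)OO
Why: Sharpless asymmetric epoxidation: with D-(−)-diethyl tartrate oxygen is delivered to the face that gives the (2R,3R)-epoxide, which fixes the tertiary centre (later C15).

Step 26
Reactants: 40
Product: 41 (3R,5S)-3,5-dimethylheptane-1,3-diol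
Conditions: NaAlH2(OCH2CH2OMe)2, THF, 0 °C → rt; aq. potassium sodium tartrate
Reagents that add atoms: none
Why: Hydroxyl-directed hydride opening of the 2,3-epoxy alcohol at C2 gives the 1,3-diol and keeps the C–O bond at the tertiary carbon, so that centre stays R.

Step 27
Reactants: 41
Product: 42 (3R,5S)-3-hydroxy-3,5-dimethylheptanoic acid
Conditions: TEMPO (2,2,6,6-tetramethylpiperidin-1-oxyl, 20 mol %), PhI(OAc)2 (2.5 equiv), MeCN/H2O, rt
Reagents that add atoms: water, O
Why: Nitroxyl-catalysed oxidation takes the primary alcohol through the aldehyde hydrate to the acid and cannot touch the tertiary alcohol.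

Step 28
Reactants: 42
Product: 44 (3R,5S)-3,5-dimethyl-3-[(triethylsilyl)oxy]heptanoic acid, via silyl ester 43 (not isolated)
Conditions: Et3SiOTf (2.5 equiv), 2,6-lutidine, CH2Cl2, −78 → 0 °C; then K2CO3, MeOH/H2O, 0 °C; citric acid to pH 4
Reagents that add atoms: triethylsilyl triflate, CC[Si](CC)(CC)OS(=O)(=O)C(F)(F)F
Why: Silylation of both the tertiary alcohol and the acid, then selective methanolysis of the labile silyl ester, protects the β-hydroxyl against acylation and retro-aldol cleavage in the later steps.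

Step 29
Reactants: 35; 44
Product: 46 C10 ester of 35 with acid 44 (C37 ketone; C39–OH free; side-chain C15 silyl ether), via mixed anhydride 45 (not isolated)
Conditions: 44, 2,4,6-Cl3C6H2COCl, Et3N, toluene, rt; then 35, 4-(dimethylamino)pyridine, toluene, rt → 40 °C
Reagents that add atoms: none
Why: Yamaguchi esterification: the mixed anhydride acylates the secondary C10 hydroxyl under nucleophilic catalysis, while the tertiary C39 hydroxyl is too hindered to react.

Step 30
Reactants: 46
Product: 47 C35-hydroxy ketone (α,α′-dihydroxy ketone; epimers at C35 of no consequence)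
Conditions: KN(SiMe3)2 (2.2 equiv), THF, −78 °C; 3-phenyl-2-(phenylsulfonyl)oxaziridine, −78 °C; aq. NH4Cl
Reagents that add atoms: 3-phenyl-2-(phenylsulfonyl)oxaziridine, O=S(=O)(c1ccccc1)N1OC1c1ccccc1
Why: Enolate hydroxylation with an N-sulfonyloxaziridine: after deprotonation of the C39 hydroxyl the ketone can enolise only toward C35 (C39 is quaternary) and is far more acidic than the ester, so oxygen enters at C35 alone.

Step 31
Reactants: 47
Product: 49 diosphenol with side-chain silyl ether (C33=C35–OH, C37 ketone), via 1,2-diketone 48 (not isolated)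
Conditions: Dess–Martin periodinane, CH2Cl2, rt; silica gel
Reagents that add atoms: none
Why: Dess–Martin oxidation of the secondary α-hydroxy ketone gives the 1,2-diketone, which can enolise only toward C33 and so tautomerises to the diosphenol, erasing the auxiliary C33 stereocentre; the tertiary alcohol is inert.

Step 32
Reactants: 49
Product: 50 CNP0110944.3 (target)
Conditions: HF·pyridine, pyridine, THF, 0 °C → rt
Reagents that add atoms: none
Why: Fluoride cleavage of the tertiary triethylsilyl ether with buffered HF·pyridine unmasks the side-chain hydroxyl under conditions that the β-hydroxy ester, the diosphenol and the allylic tertiary alcohol should tolerate.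

Compound list
1 | 4-methylpent-4-enoic acid | C=C(C)CCC(=O)O | starting material
2 | (R)-4-benzyl-1,3-oxazolidin-2-one | O=C1N[C@H](Cc2ccccc2)CO1 | starting material
3 | 4-methylpent-4-enoic pivalic anhydride (not isolated) | C=C(C)CCC(=O)OC(=O)C(C)(C)C | intermediate
4 | (R)-4-benzyl-3-(4-methylpent-4-enoyl)-1,3-oxazolidin-2-one | C=C(C)CCC(=O)N1[C@H](Cc2ccccc2)COC1=O | intermediate
5 | tert-butyl bromoacetate | CC(C)(C)OC(=O)CBr | starting material
6 | tert-butyl (3S)-3-{[(4R)-4-benzyl-2-oxo-1,3-oxazolidin-3-yl]carbonyl}-5-methylhex-5-enoate | CC(C)(C)OC(=O)C[C@H](CC(C)=C)C(=O)N1[C@H](Cc2ccccc2)COC1=O | intermediate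
7 | (2S)-4-tert-butoxy-2-(2-methylprop-2-en-1-yl)-4-oxobutanoic acid | CC(C)(C)OC(=O)C[C@H](CC(C)=C)C(=O)O | intermediate
8 | 3-methylbut-1-yne | CC(C)C#C | starting material
9 | 4-methylpent-2-yn-1-ol | CC(C)C#CCO | intermediate
10 | 1-bromo-4-methylpent-2-yne | CC(C)C#CCBr | intermediate
11 | (2S,3S)-3-(tert-butoxycarbonyl)-7-methyl-2-(2-methylprop-2-en-1-yl)oct-5-ynoic acid | CC(C)(C)OC(=O)[C@@H](CC#CC(C)C)[C@H](CC(C)=C)C(=O)O | intermediate
12 | 1-tert-butyl 4-methyl (2S,3S)-2-(4-methylpent-2-yn-1-yl)-3-(2-methylprop-2-en-1-yl)butanedioate | CC(C)(C)OC(=O)[C@@H](CC#CC(C)C)[C@H](CC(C)=C)C(=O)OC | intermediate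
13 | hexacarbonyldicobalt complex Co2(CO)6 of the alkyne of 12 (not isolated) | CC(C)(C)OC(=O)[C@@H](CC12[Co]3(=C=O)(=C=O)(=C=O)[Co]1(=C=O)(=C=O)(=C=O)C23C(C)C)[C@H](CC(C)=C)C(=O)OC | intermediate
14 | 5-tert-butyl 6-methyl (5S,6S,7aS)-7a-methyl-2-oxo-3-(propan-2-yl)-2,4,5,6,7,7a-hexahydro-1H-indene-5,6-dicarboxylate | CC(C)(C)OC(=O)[C@H]2CC3=C(C(C)C)C(=O)C[C@]3(C)C[C@@H]2C(=O)OC | intermediate
15 | 5-tert-butyl 6-methyl (2R,5S,6S,7aS)-2-hydroxy-7a-methyl-3-(propan-2-yl)-2,4,5,6,7,7a-hexahydro-1H-indene-5,6-dicarboxylate | CC(C)(C)OC(=O)[C@H]2CC3=C(C(C)C)[C@H](O)C[C@]3(C)C[C@@H]2C(=O)OC | intermediate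
16 | 5-tert-butyl 6-methyl (2R,3R,3aS,5S,6S,7aS)-2-hydroxy-7a-methyl-3-(propan-2-yl)octahydro-1H-indene-5,6-dicarboxylate | CC(C)(C)OC(=O)[C@H]2C[C@H]3[C@@H](C(C)C)[C@H](O)C[C@]3(C)C[C@@H]2C(=O)OC | intermediate
17 | N-methoxy-N-methylamide at C28 of 16, tert-butyl ester kept (not isolated) | CC(C)(C)OC(=O)[C@H]2C[C@H]3[C@@H](C(C)C)[C@H](O)C[C@]3(C)C[C@@H]2C(=O)N(C)OC | intermediate
18 | tert-butyl (2R,3R,3aS,5S,6S,7aS)-6-acetyl-2-hydroxy-7a-methyl-3-(propan-2-yl)octahydro-1H-indene-5-carboxylate | CC(C)(C)OC(=O)[C@H]2C[C@H]3[C@@H](C(C)C)[C@H](O)C[C@]3(C)C[C@@H]2C(C)=O | intermediate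
19 | tert-butyl (2R,3R,3aS,5S,6S,7aS)-2-hydroxy-7a-methyl-3-(propan-2-yl)-6-(prop-1-en-2-yl)octahydro-1H-indene-5-carboxylate | CC(C)(C)OC(=O)[C@H]2C[C@H]3[C@@H](C(C)C)[C@H](O)C[C@]3(C)C[C@@H]2C(C)=C | intermediate
20 | tert-butyldimethylsilyl ester of 21 (not isolated) | CC(C)(C)[Si](C)(C)OC(=O)[C@H]2C[C@H]3[C@@H](C(C)C)[C@H](O[Si](C)(C)C(C)(C)C)C[C@]3(C)C[C@@H]2C(C)=C | intermediate
21 | (2R,3R,3aS,5S,6S,7aS)-2-[(tert-butyldimethylsilyl)oxy]-7a-methyl-3-(propan-2-yl)-6-(prop-1-en-2-yl)octahydro-1H-indene-5-carboxylic acid | OC(=O)[C@H]2C[C@H]3[C@@H](C(C)C)[C@H](O[Si](C)(C)C(C)(C)C)C[C@]3(C)C[C@@H]2C(C)=C | intermediate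
22 | 1-[(2R,3R,3aS,5S,6S,7aS)-2-[(tert-butyldimethylsilyl)oxy]-7a-methyl-3-(propan-2-yl)-6-(prop-1-en-2-yl)octahydro-1H-inden-5-yl]ethan-1-one | CC(=O)[C@H]2C[C@H]3[C@@H](C(C)C)[C@H](O[Si](C)(C)C(C)(C)C)C[C@]3(C)C[C@@H]2C(C)=C | intermediate
23 | 2,4,6-tri(propan-2-yl)benzenesulfonyl hydrazone of 22 | CC(=NNS(=O)(=O)c1c(C(C)C)cc(C(C)C)cc1C(C)C)[C@H]2C[C@H]3[C@@H](C(C)C)[C@H](O[Si](C)(C)C(C)(C)C)C[C@]3(C)C[C@@H]2C(C)=C | intermediate
24 | (R)-4-[(tert-butyldimethylsilyl)oxy]cyclopent-2-en-1-one | O=C1C=C[C@H](O[Si](C)(C)C(C)(C)C)C1 | starting material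
25 | (3R,4R)-4-[(tert-butyldimethylsilyl)oxy]-3-methylcyclopentan-1-one (not isolated) | O=C1C[C@@H](C)[C@H](O[Si](C)(C)C(C)(C)C)C1 | intermediate
26 | (R)-4-methylcyclopent-2-en-1-one | O=C1C=C[C@H](C)C1 | intermediate
27 | (R)-2-iodo-4-methylcyclopent-2-en-1-one | O=C1C(I)=C[C@H](C)C1 | intermediate
28 | alkenyllithium from 23 (C2–Li, C2=C1H2; ring stereocentres as in 22; not isolated) | [Li]C(=C)[C@H]2C[C@H]3[C@@H](C(C)C)[C@H](O[Si](C)(C)C(C)(C)C)C[C@]3(C)C[C@@H]2C(C)=C | intermediate
29 | alkenylzinc chloride from 28 (not isolated) | Cl[Zn]C(=C)[C@H]2C[C@H]3[C@@H](C(C)C)[C@H](O[Si](C)(C)C(C)(C)C)C[C@]3(C)C[C@@H]2C(C)=C | intermediate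
30 | (4R)-4-methyl-2-{1-[(2R,3R,3aS,5S,6S,7aS)-2-[(tert-butyldimethylsilyl)oxy]-7a-methyl-3-(propan-2-yl)-6-(prop-1-en-2-yl)octahydro-1H-inden-5-yl]ethenyl}cyclopent-2-en-1-one | C=C(C1=C[C@H](C)CC1=O)[C@H]2C[C@H]3[C@@H](C(C)C)[C@H](O[Si](C)(C)C(C)(C)C)C[C@]3(C)C[C@@H]2C(C)=C | intermediate
31 | (2R,3S,4R)-epimer of 32 at C39, alkenyl cis to allyl (not isolated) | C=C([C@H]1[C@@H](CC=C)[C@H](C)CC1=O)[C@H]2C[C@H]3[C@@H](C(C)C)[C@H](O[Si](C)(C)C(C)(C)C)C[C@]3(C)C[C@@H]2C(C)=C | intermediate
32 | (2S,3S,4R)-4-methyl-3-(prop-2-en-1-yl)-2-{1-[(2R,3R,3aS,5S,6S,7aS)-2-[(tert-butyldimethylsilyl)oxy]-7a-methyl-3-(propan-2-yl)-6-(prop-1-en-2-yl)octahydro-1H-inden-5-yl]ethenyl}cyclopentan-1-one | C=C([C@@H]1[C@@H](CC=C)[C@H](C)CC1=O)[C@H]2C[C@H]3[C@@H](C(C)C)[C@H](O[Si](C)(C)C(C)(C)C)C[C@]3(C)C[C@@H]2C(C)=C | intermediate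
33 | tetracyclic ketone (C37 ketone; C39–H trans to H32; C33 methyl sp3; C2 exo-methylene; 28Z; C10 silyl ether) | C=C1[C@H]2C[C@H]3[C@@H](C(C)C)[C@H](O[Si](C)(C)C(C)(C)C)C[C@]3(C)C[C@@H]2/C(C)=C\C[C@H]2[C@H](C)CC(=O)[C@H]12 | intermediate
34 | tetracyclic α-ketol (C39–OH cis to H32; C10 silyl ether) | C=C1[C@H]2C[C@H]3[C@@H](C(C)C)[C@H](O[Si](C)(C)C(C)(C)C)C[C@]3(C)C[C@@H]2/C(C)=C\C[C@H]2[C@H](C)CC(=O)[C@@]12O | intermediate
35 | tetracyclic diol (C10–OH, C39–OH; C37 ketone) | C=C1[C@H]2C[C@H]3[C@@H](C(C)C)[C@H](O)C[C@]3(C)C[C@@H]2/C(C)=C\C[C@H]2[C@H](C)CC(=O)[C@@]12O | intermediate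
36 | (S)-1-bromo-2-methylbutane | CC[C@H](C)CBr | starting material
37 | (S)-4-methylhex-1-yne | CC[C@H](C)CC#C | intermediate
38 | dimethyl[(1E,4S)-2,4-dimethylhex-1-en-1-yl]alane (not isolated) | CC[C@H](C)C/C(C)=C/[Al](C)C | intermediate
39 | (2E,5S)-3,5-dimethylhept-2-en-1-ol | CC[C@H](C)C/C(C)=C/CO | intermediate
40 | [(2R,3R)-3-methyl-3-[(2S)-2-methylbutyl]oxiran-2-yl]methanol | CC[C@H](C)C[C@@]1(C)O[C@@H]1CO | intermediate
41 | (3R,5S)-3,5-dimethylheptane-1,3-diol | CC[C@H](C)C[C@@](C)(O)CCO | intermediate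
42 | (3R,5S)-3-hydroxy-3,5-dimethylheptanoic acid | CC[C@H](C)C[C@@](C)(O)CC(=O)O | intermediate
43 | triethylsilyl (3R,5S)-3,5-dimethyl-3-[(triethylsilyl)oxy]heptanoate (not isolated) | CC[C@H](C)C[C@@](C)(O[Si](CC)(CC)CC)CC(=O)O[Si](CC)(CC)CC | intermediate
44 | (3R,5S)-3,5-dimethyl-3-[(triethylsilyl)oxy]heptanoic acid | CC[C@H](C)C[C@@](C)(O[Si](CC)(CC)CC)CC(=O)O | intermediate
45 | mixed anhydride of 44 with 2,4,6-trichlorobenzoic acid (not isolated) | CC[C@H](C)C[C@@](C)(O[Si](CC)(CC)CC)CC(=O)OC(=O)c1c(Cl)cc(Cl)cc1Cl | intermediate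
46 | C10 ester of 35 with 44 (C37 ketone; C39–OH; C15 silyl ether) | C=C1[C@H]2C[C@H]3[C@@H](C(C)C)[C@H](OC(=O)C[C@](C)(O[Si](CC)(CC)CC)C[C@@H](C)CC)C[C@]3(C)C[C@@H]2/C(C)=C\C[C@H]2[C@H](C)CC(=O)[C@@]12O | intermediate
47 | C35-hydroxy derivative of 46 (C35 epimers) | C=C1[C@H]2C[C@H]3[C@@H](C(C)C)[C@H](OC(=O)C[C@](C)(O[Si](CC)(CC)CC)C[C@@H](C)CC)C[C@]3(C)C[C@@H]2/C(C)=C\C[C@H]2[C@H](C)C(O)C(=O)[C@@]12O | intermediate
48 | C35,C37-diketone (not isolated) | C=C1[C@H]2C[C@H]3[C@@H](C(C)C)[C@H](OC(=O)C[C@](C)(O[Si](CC)(CC)CC)C[C@@H](C)CC)C[C@]3(C)C[C@@H]2/C(C)=C\C[C@H]2[C@H](C)C(=O)C(=O)[C@@]12O | intermediate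
49 | diosphenol with C15 triethylsilyl ether | C=C1[C@H]2C[C@H]3[C@@H](C(C)C)[C@H](OC(=O)C[C@](C)(O[Si](CC)(CC)CC)C[C@@H](C)CC)C[C@]3(C)C[C@@H]2/C(C)=C\C[C@H]2C(C)=C(O)C(=O)[C@@]12O | intermediate
50 | CNP0110944.3: C10 (3R,5S)-3-hydroxy-3,5-dimethylheptanoate of the tetracyclic diosphenol (C3 S, C5 S, C6 R, C10 R, C24 S, C27 S, C32 S, C39 S; 28Z) | C=C1[C@H]2C[C@H]3[C@@H](C(C)C)[C@H](OC(=O)C[C@](C)(O)C[C@@H](C)CC)C[C@]3(C)C[C@@H]2/C(C)=C\C[C@H]2C(C)=C(O)C(=O)[C@@]12O | target

Total step count: 32. Longest linear sequence: 22 steps (steps 1–3, 6–15, 18–22, 29–32).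

Steps most likely to fail

Step 8. Alkene insertion into the cobalt complex may be too slow for this 1,1-disubstituted, 1,7-related enyne, so that decomplexation or alkyne oligomerisation takes over. The fallback sets out from 12 and returns at 14. It makes the same three bonds on nickel with an isocyanide as the one-carbon unit: 12 is treated with Ni(cod)2 (zerovalent nickel) and tert-butyl isocyanide to give the N-tert-butyl iminocyclopentene F1, and mild hydrolysis (aq. oxalic acid, THF) gives 14.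

Step 20. The eight-membered ring may fail to close across the trans C39–C32 junction, leaving cross-metathesis dimerisation of the allyl group as the main pathway. The fallback sets out from 32 and returns at 34, closing the ring in the cis-fused series. Compound 32 is hydroxylated at C39 as in step 21 to the α-ketol F2. Because its C2 methylene now lies cis to the allyl group and would close a cyclopentene, it is first masked by hydroxyl-directed epoxidation (VO(acac)2, t-BuOOH) as the epoxy alcohol F3. Ring-closing metathesis under the step 20 conditions gives the tetracyclic epoxide F4, and deoxygenation (CH3ReO3 cat., PPh3) restores the exocyclic alkene in 34.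

Step 21. Enolisation may lose regiocontrol (deprotonation at C35 instead of C39), or oxygen may be transferred to the terminal carbon C1 of the extended enolate. The fallback sets out from 33 and returns at 34. The β,γ-unsaturated ketone is isomerised into conjugation (DBU, CH2Cl2) to the tetrasubstituted enone F5. Nucleophilic epoxidation (t-BuOOH, DBU) from the face away from C31 gives the α,β-epoxy ketone F6. Base-induced epoxide-to-allylic-alcohol isomerisation with Et2Al(2,2,6,6-tetramethylpiperidide) removes a C1 proton and cleaves C2–O to give 34.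

Further compounds
F1 | step 8 | N-tert-butyl imine of 14 (iminocyclopentene) | CC(C)(C)OC(=O)[C@H]2CC3=C(C(C)C)C(=NC(C)(C)C)C[C@]3(C)C[C@@H]2C(=O)OC
F2 | step 20 | C39 α-ketol of 32 (hydroxyl trans to the allyl group, ring B open) | C=C([C@@]1(O)[C@@H](CC=C)[C@H](C)CC1=O)[C@H]2C[C@H]3[C@@H](C(C)C)[C@H](O[Si](C)(C)C(C)(C)C)C[C@]3(C)C[C@@H]2C(C)=C
F3 | step 20 | C1,C2-epoxide of F2 | C1OC1([C@@]2(O)[C@@H](CC=C)[C@H](C)CC2=O)[C@H]3C[C@H]4[C@@H](C(C)C)[C@H](O[Si](C)(C)C(C)(C)C)C[C@]4(C)C[C@@H]3C(C)=C
F4 | step 20 | tetracyclic C1,C2-epoxide of 34 | C1OC12[C@H]3C[C@H]4[C@@H](C(C)C)[C@H](O[Si](C)(C)C(C)(C)C)C[C@]4(C)C[C@@H]3/C(C)=C\C[C@H]3[C@H](C)CC(=O)[C@@]23O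
F5 | step 21 | conjugated tetrasubstituted enone (C39=C2, C1 methyl) isomer of 33 | CC=1[C@H]2C[C@H]3[C@@H](C(C)C)[C@H](O[Si](C)(C)C(C)(C)C)C[C@]3(C)C[C@@H]2/C(C)=C\C[C@H]2[C@H](C)CC(=O)C=12
F6 | step 21 | C2,C39-epoxy ketone from F5 | C[C@@]12[C@H]3C[C@H]4[C@@H](C(C)C)[C@H](O[Si](C)(C)C(C)(C)C)C[C@]4(C)C[C@@H]3/C(C)=C\C[C@H]3[C@H](C)CC(=O)[C@@]13O2
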